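Count how many lifetimes of the starting material fit into the run before integrating anything.

    starting material + reagent → target (k1 = 1.3 /M/min)
    starting material + 2 reagent → side product (k2 = 49 /M²/min)
    starting material + target ⇌ idle adduct, settled at all times (K3 = 85 /M)
    crystals ⇌ target, rate k4*(cs4 - [target]) while solid is left; crystals form when [target] > cs4 (cs4 = 9.9 mM, k4 = 0.51 /min)

| flask | starting material | reagent | time |
|---|---|---|---|
| oak | 0.014 M | 0.0150 M | 1.0 h |
| larch | 0.014 M | 0.0250 M | 1.0 h |
| alder | 0.014 M | 0.0400 M | 1.0 h |
| birch | 0.014 M | 0.0600 M | 1.0 h |

- a species is counted by the starting material in it: one idle adduct counts as two
- amounts and yields of target count idle adduct and crystals too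
- where a step has two of a species, its rate is k times that concentration squared, and two are used at each turn
- given per volume of solution although it is solid: crystals
- in an amount of target, one idle adduct counts as one target
- "hardly changes" means that all values lie within two and a half points (for a concentration: within two and a half percent of the largest)
- run time (oak): 1.0 h

* amount of target at the end, in percent of the starting material charged for oak, larch, alder, birch, in this order
* how the row runs (rises, then falls / hardly changes / rises all the way / falls all the way / falls, then rises)

**What do you count first?** Oak at its charge gives 1.83 for the lifetime count n: the run time multiplied by the pseudo-first-order loss constant of free starting material through both steps, at a held reagent level c. Birch at its charge gives 15.3, far more than oak.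

**And the yield?** I multiply the conversion, one minus e to the minus n, by the selectivity f, the rate of the target step over the rate of both steps. At the charges, oak gives 53.6% and birch 30.7%, so the row seems to fall.

**But why hold the reagent at its charge?** I should not, since oak holds 0.0150 M of reagent against 0.014 M of starting material, and each turn takes one or two reagent. So I count again at half the charge, which gives a low count m. Oak has m = 0.750, and the yield estimate becomes 41.1%. Larch has m = 1.43 and gives 51.8%. Alder gives 53.3%.

**Does that hold for birch?** No. Birch's reagent cannot fall below 0.0320 M, so I take the middle of charge and floor, 0.0460 M. With so large a count, birch's yield is its selectivity there, 36.6%.

**Where is your row weakest?** It ignores the idle adduct. The equilibrium constant times the starting concentration is 1.2, above one, so binding takes free starting material away, and I hold the oak and larch values as high. I commit to a row that rises, then falls, with its top at alder.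

The forecast gives 38.8%, 45.8%, 44.4% and 35.5%, which places larch above alder, the other way round from my row, and it reads its row thus: “The low end is kinetically limited and the high end selectivity-limited, giving a maximum”.

The flask gives 38.8%, 45.9%, 44.6% and 35.6%: the row rises, then falls, turning at a reagent concentration of 0.030 M. Oak ends with 35% of its starting material unbound, which lies between e to the minus n, 16.0%, and e to the minus m, 47.2%. For larch the same pair is 2.27% and 23.9%, and larch ends with 16.9% of its starting material.

Its constants belong to no real substance; no experiment stands behind them.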